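**Retrosynthetic overview**

1. The target is methyl isocupressate 15-palmitate (labdane numbering). The last disconnections are the C15–O acyl bond (palmitoyl chloride) and C4–C18 (methylation of the C4 ester enolate from the α face, which leaves the ester axial as C19).
2. The key disconnection takes C1–C2 and C5–C10 apart together: a thermal intramolecular Diels–Alder reaction of an acyclic triene closes rings A and B in one step, and no ring exists before it.
3. The enabling feature: ring A (C1–C5, C10) shares C5–C10 with ring B, C4 carries the carboxyl carbon C19, and C10 carries a methyl next to the C9 stereocentre. So C2=C3–C4(CO2Me)=C5 can be a diene and C1=C10(C20) an isopropenyl group on C9, joined by the tether C6–C7–C8(=C17)–C9.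
4. The triene maps onto (S)-limonene: its C4 is C9, its isopropenyl group is C10/C20/C1 (the dienophile), its C3 and C2 become C8 and C17, and its C5/C6/C1/C7 become C11/C12/C13/C16 once the ring alkene is cleaved.
5. Chain building: HWE olefination (C14, C15), α-methylenation then Claisen rearrangement (C7, C6, C5), bromo-HWE then Stille coupling (C4, C19, C3, C2).

Key step: step 11

Remark: atoms are numbered as in labdanes: C1–C10 decalin (ring A = C1–C5 and C10, ring B = C5–C10), C11–C16 side chain with the C13 methyl as C16, C17 the exocyclic methylene carbon on C8, C18 and C19 the methyl and ester carbons on C4, C20 the methyl on C10.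
Remark: the α-bromo phosphonate 13 is assumed to be a purchased reagent; if it is not, bromination of the Still–Gennari phosphonate gives it.

**Route**

Step 1
Reactants: 1 (S)-(−)-limonene
Product: 4 (5S)-7,7-dimethoxy-5-(prop-1-en-2-yl)heptan-2-one, via hydroperoxy aldehyde 2 (not isolated), via hydroperoxy acetal 3 (not isolated)
Conditions: O3 (1.0 equiv), CH2Cl2/MeOH 4:1, −78 °C; TsOH·H2O (cat.), rt; then NaHCO3, Me2S, rt
Reagents that add atoms: ozone (O=[O+][O-]); methanol (CO)
Why: Ozonolysis with differentiation of the two termini: the trisubstituted ring alkene is more electron-rich than the isopropenyl group and should be cleaved first, the carbonyl oxide at the methyl-bearing carbon is trapped by methanol while the free aldehyde is acetalised, and reduction then unveils the ketone, with the stereocentre (later C9) untouched.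

Step 2
Reactants: 4 keto acetal
Product: 5 ethyl (2E,6S)-8,8-dimethoxy-3-methyl-6-(prop-1-en-2-yl)oct-2-enoate
Conditions: ethyl (diisopropoxyphosphoryl)acetate, NaH, THF, 0 to 50 °C
Reagents that add atoms: ethyl (diisopropoxyphosphoryl)acetate (CCOC(=O)CP(=O)(OC(C)C)OC(C)C)
Why: Horner–Wadsworth–Emmons olefination of the methyl ketone, in which the bulky diisopropyl phosphonate should favour the (E)-trisubstituted enoate (C13=C14), while the acetal and the isopropenyl group are inert to the base.

Step 3
Reactants: 5 enoate
Product: 6 (2E,6S)-8,8-dimethoxy-3-methyl-6-(prop-1-en-2-yl)oct-2-en-1-ol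
Conditions: i-Bu2AlH (2.2 equiv), CH2Cl2, −78 °C; aq. potassium sodium tartrate
Reagents that add atoms: none
Why: 1,2-Reduction of the enoate to the allylic alcohol by i-Bu2AlH at low temperature, which leaves the acetal intact, and any (2Z) isomer from step 2 is removed here by chromatography.

Step 4
Reactants: 6 allylic alcohol
Product: 7 tert-butyl{[(2E,6S)-8,8-dimethoxy-3-methyl-6-(prop-1-en-2-yl)oct-2-en-1-yl]oxy}diphenylsilane
Conditions: TBDPSCl, imidazole, CH2Cl2, rt
Reagents that add atoms: tert-butyl(chloro)diphenylsilane (CC(C)(C)[Si](Cl)(c1ccccc1)c1ccccc1)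
Why: Silylation of the primary allylic alcohol, with the TBDPS ether chosen because it should survive the acid of step 5, the heat of steps 8 and 11 and the bases of steps 9 and 13.

Step 5
Reactants: 7 silyl ether acetal
Product: 8 (3S,6E)-8-[(tert-butyldiphenylsilyl)oxy]-6-methyl-3-(prop-1-en-2-yl)oct-6-enal
Conditions: PPTS (cat.), acetone/H2O 10:1, 50 °C
Reagents that add atoms: water (O)
Why: Mild acid-catalysed acetal hydrolysis that frees the aldehyde without touching the silyl ether or the alkenes.

Step 6
Reactants: 8 aldehyde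
Product: 9 (3R,6E)-8-[(tert-butyldiphenylsilyl)oxy]-6-methyl-2-methylidene-3-(prop-1-en-2-yl)oct-6-enal
Conditions: 37% aq. CH2O, pyrrolidine (10 mol %), propionic acid (10 mol %), i-PrOH, 45 °C
Reagents that add atoms: formaldehyde (C=O)
Why: Amine-catalysed Mannich condensation and elimination (α-methylenation of an aldehyde), which adds the carbon that becomes C7, while the stereocentre is β to the carbonyl group and is not enolised.

Step 7
Reactants: 9 enal
Product: 10 (3R,6E)-8-[(tert-butyldiphenylsilyl)oxy]-6-methyl-2-methylidene-3-(prop-1-en-2-yl)oct-6-en-1-ol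
Conditions: NaBH4, CeCl3·7H2O, MeOH, 0 °C
Reagents that add atoms: none
Why: Luche reduction, a selective 1,2-hydride addition to the enal that gives the 2-substituted allylic alcohol.

Step 8
Reactants: 10 allylic alcohol
Product: 12 (5R,8E)-10-[(tert-butyldiphenylsilyl)oxy]-8-methyl-4-methylidene-5-(prop-1-en-2-yl)dec-8-enal, via allyl vinyl ether 11 (not isolated)
Conditions: ethyl vinyl ether (solvent), Hg(OAc)2 (0.3 equiv), reflux; concentrate; toluene, 150 °C, sealed tube
Reagents that add atoms: ethyl vinyl ether (C=COCC)
Why: Hg(OAc)2-catalysed vinyl ether exchange followed by Claisen rearrangement, in which the [3,3] shift joins the vinyl carbon to the methylene carbon (now C7) and turns the former carbinol carbon into the exocyclic methylene C17, so the C5 aldehyde is obtained two carbons longer with no new stereocentre.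

Step 9
Reactants: 12 aldehyde; 13 methyl 2-bromo-2-[bis(2,2,2-trifluoroethoxy)phosphoryl]acetate
Product: 14 methyl (2E,7R,10E)-2-bromo-12-[(tert-butyldiphenylsilyl)oxy]-10-methyl-6-methylidene-7-(prop-1-en-2-yl)dodeca-2,10-dienoate
Conditions: t-BuOK, 18-crown-6, THF, −78 °C
Reagents that add atoms: none
Why: Horner–Wadsworth–Emmons olefination with a bis(trifluoroethyl) phosphonate (Still–Gennari type kinetic control), which should give the (E)-α-bromo enoate with the chain cis to the ester, the geometry the diene needs.

Step 10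
Reactants: 14 bromo enoate
Product: 15 methyl (2Z,7R,10E)-12-[(tert-butyldiphenylsilyl)oxy]-2-ethenyl-10-methyl-6-methylidene-7-(prop-1-en-2-yl)dodeca-2,10-dienoate
Conditions: tributyl(vinyl)stannane, Pd(PPh3)4 (5 mol %), CuI (10 mol %), CsF, DMF, 45 °C
Reagents that add atoms: tributyl(vinyl)stannane (C=C[Sn](CCCC)(CCCC)CCCC)
Why: Stille cross-coupling with retention of alkene geometry (oxidative addition of the zerovalent palladium complex to the C–Br bond, vinyl transfer from tin, reductive elimination), which should give the (2Z)-2-vinyl enoate in which C6 is trans to the vinyl group.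

Step 11
Reactants: 15 triene ester
Product: 16 methyl 15-[(tert-butyldiphenylsilyl)oxy]-18-norlabda-3,8(17),13E-trien-19-oate (trans-decalin; 5α-H, 9α-H, 10β-methyl)
Conditions: toluene (0.01 M), BHT (cat.), 180 °C, sealed tube, argon
Reagents that add atoms: none
Why: Thermal intramolecular Diels–Alder reaction (type 1, 1,7,9-decatriene class): the s-cis 2-(methoxycarbonyl)diene C2=C3–C4=C5 and the isopropenyl alkene C10=C1 combine in a concerted, asynchronous [4+2] step that forms C1–C2 and C5–C10 and leaves the C3=C4 enoate; the closest known reactions are thermal cyclisations of 1,7,9-decatrienes that carry an ester, bromine or silyl group on the inner diene carbon next to the tether, and of trienes whose 1,1-disubstituted dienophile creates an angular methyl group. Ring A is closed as the cyclohexene of the cycloaddition itself and ring B as the six-membered carbocycle spanned by the four-carbon tether C6–C9 (fused mode, the bridged mode being out of reach for a four-atom tether). C5 and C10 should arise from the transition state with a chair-like tether in which the tether leaves C10 on the side away from the diene and the C10 methyl lies under it, which gives the trans ring fusion; the C4 ester, cis to C6 on the diene, acts as a steric directing group because it clashes with the folded C6–C7 segment in the cis-fused alternative. The facial sense is set by the C9 stereocentre from limonene: its side chain takes the equatorial position of the forming chair and its hydrogen eclipses the isopropenyl double bond, which puts the C10 methyl and the C9 hydrogen anti as in the labdane. The step needs periselectivity for the isopropenyl group, and the substrate secures it because the C8 methylene is only two atoms from the diene and the side-chain alkene is trisubstituted and remote, while the diene geometry (C6 trans to the vinyl group) rules out a 1,5-hydrogen shift and high dilution with BHT holds back dimerisation of the electron-poor diene.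

Step 12
Reactants: 16 bicyclic enoate
Product: 17 methyl 15-[(tert-butyldiphenylsilyl)oxy]-18-norlabda-8(17),13E-dien-19-oate (mixture of C4 epimers)
Conditions: Mg turnings, MeOH, 0 °C to rt
Reagents that add atoms: none
Why: Conjugate reduction of the enoate with magnesium in methanol (electron transfer and protonation), which spares the isolated alkenes and the silyl ether, and the C4 epimer mixture converges in step 13.

Step 13
Reactants: 17 saturated ester
Product: 19 methyl (4S,5R,9S,10R)-15-[(tert-butyldiphenylsilyl)oxy]labda-8(17),13E-dien-19-oate, via lithium ester enolate 18 (not isolated)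
Conditions: LiN(i-Pr)2 (LDA), THF, −78 to 0 °C; MeI, DMPU, −78 °C to rt
Reagents that add atoms: iodomethane (CI)
Why: Alkylation of the exocyclic ester enolate, in which iodomethane should approach C4 from the α face (equatorial, anti to the axial C10 methyl), so the new methyl is C18 and the ester becomes the axial C19 group, which sets the C4 quaternary centre.

Step 14
Reactants: 19 silyl ether
Product: 20 methyl isocupressate, methyl (4S,5R,9S,10R)-15-hydroxylabda-8(17),13E-dien-19-oate
Conditions: Bu4NF, THF, rt
Reagents that add atoms: none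
Why: Fluoride-mediated cleavage of the silyl ether, driven by the strong Si–F bond, to which the hindered C19 ester is inert.

Step 15
Reactants: 20 methyl isocupressate; 21 hexadecanoyl chloride (palmitoyl chloride)
Product: 22 methyl (4S,5R,9S,10R)-15-(hexadecanoyloxy)labda-8(17),13E-dien-19-oate (CNP0157008.1)
Conditions: Et3N, DMAP (cat.), CH2Cl2, 0 °C to rt
Reagents that add atoms: none
Why: Acylation of the primary allylic alcohol with the acid chloride under nucleophilic catalysis by DMAP (esterification), with no stereocentre involved.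

**Compound list**

1 | (S)-(−)-limonene | CC1=CC[C@H](CC1)C(C)=C | starting material
2 | (3S)-6-hydroperoxy-6-methoxy-3-(prop-1-en-2-yl)heptanal (mixture at C6) | C=C(C)[C@H](CC=O)CCC(C)(OC)OO | intermediate
3 | (5S)-2-hydroperoxy-2,7,7-trimethoxy-5-(prop-1-en-2-yl)heptane (mixture at C2) | C=C(C)[C@H](CC(OC)OC)CCC(C)(OC)OO | intermediate
4 | (5S)-7,7-dimethoxy-5-(prop-1-en-2-yl)heptan-2-one | C=C(C)[C@H](CC(OC)OC)CCC(C)=O | intermediate
5 | ethyl (2E,6S)-8,8-dimethoxy-3-methyl-6-(prop-1-en-2-yl)oct-2-enoate | C=C(C)[C@H](CC(OC)OC)CC/C(C)=C/C(=O)OCC | intermediate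
6 | (2E,6S)-8,8-dimethoxy-3-methyl-6-(prop-1-en-2-yl)oct-2-en-1-ol | C=C(C)[C@H](CC(OC)OC)CC/C(C)=C/CO | intermediate
7 | tert-butyl{[(2E,6S)-8,8-dimethoxy-3-methyl-6-(prop-1-en-2-yl)oct-2-en-1-yl]oxy}diphenylsilane | C=C(C)[C@H](CC(OC)OC)CC/C(C)=C/CO[Si](c1ccccc1)(c1ccccc1)C(C)(C)C | intermediate
8 | (3S,6E)-8-[(tert-butyldiphenylsilyl)oxy]-6-methyl-3-(prop-1-en-2-yl)oct-6-enal | C=C(C)[C@H](CC=O)CC/C(C)=C/CO[Si](c1ccccc1)(c1ccccc1)C(C)(C)C | intermediate
9 | (3R,6E)-8-[(tert-butyldiphenylsilyl)oxy]-6-methyl-2-methylidene-3-(prop-1-en-2-yl)oct-6-enal | C=C(C)[C@H](C(=C)C=O)CC/C(C)=C/CO[Si](c1ccccc1)(c1ccccc1)C(C)(C)C | intermediate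
10 | (3R,6E)-8-[(tert-butyldiphenylsilyl)oxy]-6-methyl-2-methylidene-3-(prop-1-en-2-yl)oct-6-en-1-ol | C=C(C)[C@H](C(=C)CO)CC/C(C)=C/CO[Si](c1ccccc1)(c1ccccc1)C(C)(C)C | intermediate
11 | vinyl ether of 10 (O-ethenyl derivative, same configuration) | C=C(C)[C@H](C(=C)COC=C)CC/C(C)=C/CO[Si](c1ccccc1)(c1ccccc1)C(C)(C)C | intermediate
12 | (5R,8E)-10-[(tert-butyldiphenylsilyl)oxy]-8-methyl-4-methylidene-5-(prop-1-en-2-yl)dec-8-enal | C=C(C)[C@H](C(=C)CCC=O)CC/C(C)=C/CO[Si](c1ccccc1)(c1ccccc1)C(C)(C)C | intermediate
13 | methyl 2-bromo-2-[bis(2,2,2-trifluoroethoxy)phosphoryl]acetate | COC(=O)C(Br)P(=O)(OCC(F)(F)F)OCC(F)(F)F | starting material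
14 | methyl (2E,7R,10E)-2-bromo-12-[(tert-butyldiphenylsilyl)oxy]-10-methyl-6-methylidene-7-(prop-1-en-2-yl)dodeca-2,10-dienoate | C=C(C)[C@H](C(=C)CC/C=C(/Br)C(=O)OC)CC/C(C)=C/CO[Si](c1ccccc1)(c1ccccc1)C(C)(C)C | intermediate
15 | methyl (2Z,7R,10E)-12-[(tert-butyldiphenylsilyl)oxy]-2-ethenyl-10-methyl-6-methylidene-7-(prop-1-en-2-yl)dodeca-2,10-dienoate | C=C(C)[C@H](C(=C)CC/C=C(/C=C)C(=O)OC)CC/C(C)=C/CO[Si](c1ccccc1)(c1ccccc1)C(C)(C)C | intermediate
16 | methyl 15-[(tert-butyldiphenylsilyl)oxy]-18-norlabda-3,8(17),13E-trien-19-oate (5α-H, 9α-H, 10β-methyl) | C=C1CC[C@@H]2[C@](C)(CCC=C2C(=O)OC)[C@H]1CC/C(C)=C/CO[Si](c1ccccc1)(c1ccccc1)C(C)(C)C | intermediate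
17 | methyl 15-[(tert-butyldiphenylsilyl)oxy]-18-norlabda-8(17),13E-dien-19-oate (5α-H, 9α-H, 10β-methyl; C4 epimers) | C=C1CC[C@@H]2[C@](C)(CCCC2C(=O)OC)[C@H]1CC/C(C)=C/CO[Si](c1ccccc1)(c1ccccc1)C(C)(C)C | intermediate
18 | lithium enolate of 17 (exocyclic C4=C19 ketene acetal) | C=C1CC[C@@H]2[C@](C)(CCCC2=C(OC)O[Li])[C@H]1CC/C(C)=C/CO[Si](c1ccccc1)(c1ccccc1)C(C)(C)C | intermediate
19 | methyl (4S,5R,9S,10R)-15-[(tert-butyldiphenylsilyl)oxy]labda-8(17),13E-dien-19-oate | C=C1CC[C@@H]2[C@](C)(CCC[C@]2(C)C(=O)OC)[C@H]1CC/C(C)=C/CO[Si](c1ccccc1)(c1ccccc1)C(C)(C)C | intermediate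
20 | methyl isocupressate, methyl (4S,5R,9S,10R)-15-hydroxylabda-8(17),13E-dien-19-oate | C=C1CC[C@@H]2[C@](C)(CCC[C@]2(C)C(=O)OC)[C@H]1CC/C(C)=C/CO | intermediate
21 | hexadecanoyl chloride (palmitoyl chloride) | CCCCCCCCCCCCCCCC(=O)Cl | starting material
22 | methyl (4S,5R,9S,10R)-15-(hexadecanoyloxy)labda-8(17),13E-dien-19-oate (CNP0157008.1) | C=C1CC[C@@H]2[C@](C)(CCC[C@]2(C)C(=O)OC)[C@H]1CC/C(C)=C/COC(=O)CCCCCCCCCCCCCCC | target

**Step count and risks**

Total step count: 15. Longest linear sequence: 15 steps (1 to 22); 13 and 21 are purchased.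

Steps most likely to fail:

- **Step 11 (cycloaddition).** Stereocontrol may be lost, either through the cis-fused transition state or through the one with the side chain axial. The electron-poor diene may also be consumed by dimerisation, or by Cope-type scrambling through the C4=C5/C8=C17 1,5-diene, before the unactivated isopropenyl group reacts. The fallback takes the ester off the diene and lets a bromine atom on C4 steer the ring fusion. It sets out from aldehyde 12. Corey–Fuchs olefination (CBr4, PPh3, CH2Cl2, 0 °C) should give the dibromoalkene F1. A Stille coupling with tributyl(vinyl)stannane (Pd2(dba)3, tri(2-furyl)phosphine, toluene), which is expected to engage only the bromide trans to the chain, should give the (Z)-2-bromo-1,3-diene F2. Thermal intramolecular Diels–Alder reaction of F2 (toluene, 180 °C), with bromine as the steric directing group and a diene that is no longer a Michael acceptor, should give the bicyclic vinyl bromide F3. Methoxycarbonylation (Pd(OAc)2, dppp, CO, MeOH, Et3N, DMF, 70 °C) would then install C19 and return to the route at 16.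

- **Step 9 (bromo-HWE).** The E/Z ratio of the olefination may erode, or the bromo enoate may isomerise. This would pass into 15 as the diene with C6 cis to the vinyl group, which cannot cyclise. The fallback fixes the geometry by a syn addition to an alkyne and replaces steps 9 and 10. It sets out from aldehyde 12. Seyferth–Gilbert homologation with the Ohira–Bestmann reagent (K2CO3, MeOH) should give the terminal alkyne F4. Deprotonation with n-BuLi and acylation with methyl chloroformate should give the ynoate F5. Hydrostannation (Bu3SnH, Pd(PPh3)4, THF), a syn addition with tin at the α-carbon, should give the (E)-α-stannyl enoate F6. Stille coupling with vinyl bromide (Pd(PPh3)4, CuI, DMF) would then return to the route at 15.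

- **Step 1 (ozonolysis).** Ozone may over-oxidise and also attack the isopropenyl group, whose carbons are the later dienophile. The fallback separates alkene selection from cleavage. It sets out from 1. Epoxidation with mCPBA (CH2Cl2, 0 °C), selective for the trisubstituted alkene, should give limonene 1,2-oxide F7. H5IO6 in THF/H2O (epoxide opening and glycol cleavage in one pot) should give the keto aldehyde F8. Aldehyde-selective acetalisation (CH(OMe)3, MeOH, NH4Cl) would then return to the route at 4.

Further compounds
F1 | step 11 | (6R,9E)-1,1-dibromo-11-[(tert-butyldiphenylsilyl)oxy]-9-methyl-5-methylidene-6-(prop-1-en-2-yl)undeca-1,9-diene | C=C(C)[C@H](C(=C)CCC=C(Br)Br)CC/C(C)=C/CO[Si](c1ccccc1)(c1ccccc1)C(C)(C)C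
F2 | step 11 | (3Z,8R,11E)-3-bromo-13-[(tert-butyldiphenylsilyl)oxy]-11-methyl-7-methylidene-8-(prop-1-en-2-yl)trideca-1,3,11-triene | C=C(C)[C@H](C(=C)CC/C=C(/C=C)Br)CC/C(C)=C/CO[Si](c1ccccc1)(c1ccccc1)C(C)(C)C
F3 | step 11 | 4-bromo-15-[(tert-butyldiphenylsilyl)oxy]-18,19-dinorlabda-3,8(17),13E-triene (5α-H, 9α-H, 10β-methyl) | C=C1CC[C@@H]2[C@](C)(CCC=C2Br)[C@H]1CC/C(C)=C/CO[Si](c1ccccc1)(c1ccccc1)C(C)(C)C
F4 | step 9 | tert-butyl{[(2E,6R)-3-methyl-7-methylidene-6-(prop-1-en-2-yl)undec-2-en-10-yn-1-yl]oxy}diphenylsilane | C=C(C)[C@H](C(=C)CCC#C)CC/C(C)=C/CO[Si](c1ccccc1)(c1ccccc1)C(C)(C)C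
F5 | step 9 | methyl (7R,10E)-12-[(tert-butyldiphenylsilyl)oxy]-10-methyl-6-methylidene-7-(prop-1-en-2-yl)dodec-10-en-2-ynoate | C=C(C)[C@H](C(=C)CCC#CC(=O)OC)CC/C(C)=C/CO[Si](c1ccccc1)(c1ccccc1)C(C)(C)C
F6 | step 9 | methyl (2E,7R,10E)-12-[(tert-butyldiphenylsilyl)oxy]-10-methyl-6-methylidene-7-(prop-1-en-2-yl)-2-(tributylstannyl)dodeca-2,10-dienoate | C=C(C)[C@H](C(=C)CC/C=C(/[Sn](CCCC)(CCCC)CCCC)C(=O)OC)CC/C(C)=C/CO[Si](c1ccccc1)(c1ccccc1)C(C)(C)C
F7 | step 1 | (4S)-limonene 1,2-oxide, (4S)-1-methyl-4-(prop-1-en-2-yl)-7-oxabicyclo[4.1.0]heptane (cis/trans mixture) | CC12OC1C[C@H](CC2)C(C)=C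
F8 | step 1 | (3S)-6-oxo-3-(prop-1-en-2-yl)heptanal | C=C(C)[C@H](CC=O)CCC(C)=O
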